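Ring D, the group on which the plan rests, is a benzene ring: C1 carries the benzylic CH2 bound to the quaternary carbon of ring C, C2 carries a free OH, and C5 (para to that OH) carries the O-sulfate. These two differently substituted oxygens are obtained by making ring D last, from the propargyl alkyne of 27 and chromium carbene 35 (three ring C–C bonds).
27 ⇐ ketone 25 (methylenation, alkyne desilylation) ⇐ ring-A silyl enol ether 19 + bicyclic aldehyde 13 (aldol, dehydration and conjugate reduction make the two-carbon tether).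
19 ⇐ (S)-4-silyloxy-3-methylcyclohexenone 16 + homoprenyl Grignard reagent (anti to the silyloxy group); 16 ⇐ 2-methylcyclohexenone 1 (CBS reduction, silylation, allylic oxidation).
13 ⇐ aldehyde 11 (one-carbon homologation) ⇐ Diels–Alder adduct 10 (alkene migration) ⇐ diene 8 + methacrolein ⇐ ketone 4 ⇐ 1 (asymmetric conjugate methylation–propargylation).
Order of ring formation: ring C (carried in from 1), ring B (step 4), ring A (carried in from 1, attached in step 12), ring D (step 19).
Key step: step 19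

Remark: the sulfate-bearing compounds 40–42 are drawn as aryl hydrogen sulfates; they would be handled as pyridinium, potassium or sodium salts, which differ only in the counter-ion.
Remark: in step 1 the ligand enantiomer that gives the (3S)-enolate 3 is chosen by trial. The sense of induction of the chiral Lewis acid in step 4 is taken from the usual models; should the antipode form, the mirror-image catalyst is used.
Abbreviations in names: Oct = (1R,5R,6S)-1,5,6-trimethyl-5-[3-(trimethylsilyl)prop-2-yn-1-yl]-1,2,3,4,5,6,7,8-octahydronaphthalen-1-yl; Terp = {(1R,2S,5R)-5-[2-((1R,2S,3S)-3-[(tert-butyldimethylsilyl)oxy]-2-methyl-6-methylidene-2-(4-methylpent-3-en-1-yl)cyclohexyl)ethyl]-1,2,5-trimethyl-1,2,3,4,5,6,7,8-octahydronaphthalen-1-yl}methyl.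

Step 1
Reactants: 1 2-methylcyclohex-2-en-1-one; 2 3-bromo-1-(trimethylsilyl)prop-1-yne
Product: 4 (2R,3S)-2,3-dimethyl-2-[3-(trimethylsilyl)prop-2-yn-1-yl]cyclohexan-1-one, via bromomagnesium enolate 3 (not isolated)
Conditions: MeMgBr, Cu(OTf)2 (3 mol %), the appropriate enantiomer of 1-(1-hydroxy-4-methylpentan-2-yl)-3-(2,4,6-trimethylphenyl)-4,5-dihydroimidazolium hexafluorophosphate (4 mol %), Et2O, −30 °C; then 2, DMPU, THF, −30 °C → rt
Reagents that add atoms: methylmagnesium bromide, C[Mg]Br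
Why: Copper-catalysed asymmetric conjugate addition of the Grignard reagent (chiral N-heterocyclic carbene ligand) should set the C3 methyl stereocentre under ligand control, and the magnesium enolate is then C-alkylated by the propargylic bromide on the face anti to that methyl, which puts the two methyl groups cis and creates the quaternary C2; the silyl cap suppresses allenyl (SN2') products.

Step 2
Reactants: 4 (2R,3S)-2,3-dimethyl-2-[3-(trimethylsilyl)prop-2-yn-1-yl]cyclohexan-1-one
Product: 6 (5S,6R)-5,6-dimethyl-6-[3-(trimethylsilyl)prop-2-yn-1-yl]cyclohex-1-en-1-yl trifluoromethanesulfonate, via potassium enolate 5 (not isolated)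
Conditions: KN(SiMe3)2, THF, −78 °C; then PhNTf2, −78 → 0 °C
Reagents that add atoms: N-phenylbis(trifluoromethanesulfonimide), O=S(=O)(N(c1ccccc1)S(=O)(=O)C(F)(F)F)C(F)(F)F
Why: Only C6 can enolise because C2 is quaternary, so deprotonation and O-sulfonylation of the enolate should give a single enol triflate without touching the stereocentres.

Step 3
Reactants: 6 (5S,6R)-5,6-dimethyl-6-[3-(trimethylsilyl)prop-2-yn-1-yl]cyclohex-1-en-1-yl trifluoromethanesulfonate; 7 tributyl(ethenyl)stannane
Product: 8 (5S,6R)-1-ethenyl-5,6-dimethyl-6-[3-(trimethylsilyl)prop-2-yn-1-yl]cyclohex-1-ene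
Conditions: Pd(PPh3)4 (5 mol %), LiCl, THF, 65 °C
Reagents that add atoms: none
Why: Stille coupling of the vinyl triflate (chloride-assisted oxidative addition to zerovalent palladium, then vinyl transfer from tin) should give the 1,3-diene, the silyl-capped alkyne being inert in the absence of copper.

Step 4
Reactants: 8 (5S,6R)-1-ethenyl-5,6-dimethyl-6-[3-(trimethylsilyl)prop-2-yn-1-yl]cyclohex-1-ene; 9 2-methylprop-2-enal
Product: 10 (1S,5R,6S)-1,5,6-trimethyl-5-[3-(trimethylsilyl)prop-2-yn-1-yl]-1,2,3,5,6,7,8,8a-octahydronaphthalene-1-carbaldehyde (C8a epimers)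
Conditions: (S)-1-(2-methylphenyl)-3,3-diphenyltetrahydro-1H,3H-pyrrolo[1,2-c][1,3,2]oxazaborole·Tf2NH (20 mol %), CH2Cl2, −78 → −40 °C
Reagents that add atoms: none
Why: Lewis-acid-catalysed Diels–Alder reaction with "ortho" regiochemistry (the vinyl CH2 terminus bonds to the enal β-carbon and the ring CH terminus to the α-carbon), in which the configuration of the new quaternary C1 depends only on which face of the catalyst-bound enal is attacked (the Re face at the α-carbon, the other being shielded by the catalyst), so that it is set by the catalyst independently of endo/exo and diene-face preferences, whose C8a epimers converge in step 5.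

Step 5
Reactants: 10 (1S,5R,6S)-1,5,6-trimethyl-5-[3-(trimethylsilyl)prop-2-yn-1-yl]-1,2,3,5,6,7,8,8a-octahydronaphthalene-1-carbaldehyde
Product: 11 (1S,5R,6S)-1,5,6-trimethyl-5-[3-(trimethylsilyl)prop-2-yn-1-yl]-1,2,3,4,5,6,7,8-octahydronaphthalene-1-carbaldehyde
Conditions: TsOH·H2O (10 mol %), toluene, 60 °C
Reagents that add atoms: none
Why: Brønsted-acid-catalysed alkene isomerisation, in which protonation at C4 gives the tertiary C4a cation and loss of H-8a should deliver the tetrasubstituted C4a=C8a alkene, the most substituted isomer and the one adopted by rearranged drimane-type octalins with this substitution, while the quaternary C1 and the non-enolisable aldehyde cannot epimerise.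

Step 6
Reactants: 11 (1S,5R,6S)-1,5,6-trimethyl-5-[3-(trimethylsilyl)prop-2-yn-1-yl]-1,2,3,4,5,6,7,8-octahydronaphthalene-1-carbaldehyde
Product: 12 (1R,5R,6S)-1-(2-methoxyethenyl)-1,5,6-trimethyl-5-[3-(trimethylsilyl)prop-2-yn-1-yl]-1,2,3,4,5,6,7,8-octahydronaphthalene (E/Z mixture)
Conditions: Ph3PCH2OMe Cl, KN(SiMe3)2, THF, 0 °C → rt
Reagents that add atoms: (methoxymethyl)triphenylphosphonium chloride, COC[P+](c1ccccc1)(c1ccccc1)c1ccccc1.[Cl-]
Why: Wittig olefination with the unstabilised methoxymethylene ylide, which tolerates neopentyl-type non-enolisable aldehydes, should add the one carbon needed for the two-carbon tether.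

Step 7
Reactants: 12 (1R,5R,6S)-1-(2-methoxyethenyl)-1,5,6-trimethyl-5-[3-(trimethylsilyl)prop-2-yn-1-yl]-1,2,3,4,5,6,7,8-octahydronaphthalene
Product: 13 2-(Oct)acetaldehyde
Conditions: 2 M HCl, THF, rt
Reagents that add atoms: water, O
Why: Acid hydrolysis of the enol ether (C-protonation, then collapse of the hemiacetal) should unmask the homologous aldehyde under conditions too mild to affect the tetrasubstituted alkene or the alkynylsilane.

Step 8
Reactants: 1 2-methylcyclohex-2-en-1-one
Product: 14 (1S)-2-methylcyclohex-2-en-1-ol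
Conditions: (R)-1-methyl-3,3-diphenyltetrahydro-1H,3H-pyrrolo[1,2-c][1,3,2]oxazaborole (10 mol %), catecholborane, toluene, −78 °C
Reagents that add atoms: none
Why: Corey–Bakshi–Shibata reduction, in which the α-methylalkenyl side of the enone acts as the large group, so that the (R)-catalyst should deliver hydride to the face that gives the (S)-allylic alcohol by 1,2-addition only.

Step 9
Reactants: 14 (1S)-2-methylcyclohex-2-en-1-ol
Product: 15 tert-butyldimethyl{[(1S)-2-methylcyclohex-2-en-1-yl]oxy}silane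
Conditions: t-BuMe2SiCl, imidazole, DMF, rt
Reagents that add atoms: tert-butyldimethylsilyl chloride, CC(C)(C)[Si](C)(C)Cl
Why: Standard silylation of a secondary allylic alcohol gives the bulky ether that later controls the face of the conjugate addition.

Step 10
Reactants: 15 tert-butyldimethyl{[(1S)-2-methylcyclohex-2-en-1-yl]oxy}silane
Product: 16 (4S)-4-[(tert-butyldimethylsilyl)oxy]-3-methylcyclohex-2-en-1-one
Conditions: Rh2(caprolactamate)4 (1 mol %), t-BuOOH (70 % aq.), K2CO3 (cat.), CH2Cl2, rt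
Reagents that add atoms: tert-butyl hydroperoxide, CC(C)(C)OO
Why: Dirhodium-catalysed allylic oxidation, in which the tert-butylperoxyl radical should abstract hydrogen from the unhindered ring methylene C4 and not from the methyl group or the silyloxy-shielded C1–H, the allylic peroxide then collapsing to the enone with the carbinol stereocentre untouched.

Step 11
Reactants: 16 (4S)-4-[(tert-butyldimethylsilyl)oxy]-3-methylcyclohex-2-en-1-one; 17 5-bromo-2-methylpent-2-ene
Product: 19 tert-butyldimethyl{[(1S,2S)-2-methyl-2-(4-methylpent-3-en-1-yl)-4-[(trimethylsilyl)oxy]cyclohex-3-en-1-yl]oxy}silane, via homoprenylmagnesium bromide 18 (not isolated)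
Conditions: 17, Mg, THF, rt; then 16, CuBr·SMe2 (10 mol %), Me3SiCl, DMPU, THF, −78 °C; Et3N work-up
Reagents that add atoms: chlorotrimethylsilane, C[Si](C)(C)Cl
Why: Copper-catalysed conjugate addition of the Grignard reagent accelerated by Me3SiCl, in which the nucleophile should attack C3 anti to the pseudoaxial silyloxy group at C4 and so set the quaternary centre with the homoprenyl chain trans to oxygen, the enolate being trapped regiospecifically as its silyl enol ether.

Step 12
Reactants: 19 tert-butyldimethyl{[(1S,2S)-2-methyl-2-(4-methylpent-3-en-1-yl)-4-[(trimethylsilyl)oxy]cyclohex-3-en-1-yl]oxy}silane; 13 2-(Oct)acetaldehyde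
Product: 21 (3S,4S)-4-[(tert-butyldimethylsilyl)oxy]-2-[1-hydroxy-2-(Oct)ethyl]-3-methyl-3-(4-methylpent-3-en-1-yl)cyclohexan-1-one (C2/carbinol epimer mixture), via lithium enolate 20 (not isolated)
Conditions: MeLi, THF, 0 °C; then 13, −78 °C; then H2O
Reagents that add atoms: none
Why: MeLi cleaves the silyl enol ether to the regiodefined lithium enolate, whose aldol addition to the unhindered aldehyde at −78 °C should outpace proton transfer; the two new stereocentres are of no consequence because one is eliminated in step 13 and the other is reset in step 14.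

Step 13
Reactants: 21 (3S,4S)-4-[(tert-butyldimethylsilyl)oxy]-2-[1-hydroxy-2-(Oct)ethyl]-3-methyl-3-(4-methylpent-3-en-1-yl)cyclohexan-1-one
Product: 23 (3S,4S)-4-[(tert-butyldimethylsilyl)oxy]-3-methyl-3-(4-methylpent-3-en-1-yl)-2-[2-(Oct)ethylidene]cyclohexan-1-one (E/Z mixture), via methanesulfonate 22 (not isolated)
Conditions: MsCl, Et3N, CH2Cl2, 0 °C; then 1,8-diazabicyclo[5.4.0]undec-7-ene (DBU), rt
Reagents that add atoms: none
Why: Mesylation and E1cB elimination should give the conjugated exocyclic enone, the only α,β-unsaturated isomer possible because the other neighbour of C2 is quaternary; its geometry does not matter.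

Step 14
Reactants: 23 (3S,4S)-4-[(tert-butyldimethylsilyl)oxy]-3-methyl-3-(4-methylpent-3-en-1-yl)-2-[2-(Oct)ethylidene]cyclohexan-1-one
Product: 25 (2S,3S,4S)-4-[(tert-butyldimethylsilyl)oxy]-3-methyl-3-(4-methylpent-3-en-1-yl)-2-[2-(Oct)ethyl]cyclohexan-1-one, via ketone C2-epimer mixture 24 (not isolated)
Conditions: [(Ph3P)CuH]6 (0.4 equiv), benzene, H2O (2 equiv), rt; then DBU (cat.), CH2Cl2, rt
Reagents that add atoms: none
Why: Conjugate reduction by the phosphine-stabilised copper hydride hexamer, which ignores isolated alkenes and the silyl alkyne, followed by amidine equilibration of the α-centre should give the thermodynamic epimer with the new side chain equatorial, trans to the equatorial homoprenyl chain and cis to the axial methyl, as in 9-substituted 8-oxodrimanes.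

Step 15
Reactants: 25 (2S,3S,4S)-4-[(tert-butyldimethylsilyl)oxy]-3-methyl-3-(4-methylpent-3-en-1-yl)-2-[2-(Oct)ethyl]cyclohexan-1-one
Product: 26 tert-butyldimethyl{[(1S,2S,3R)-2-methyl-4-methylidene-2-(4-methylpent-3-en-1-yl)-3-[2-(Oct)ethyl]cyclohexyl]oxy}silane
Conditions: Ph3PCH3Br, KN(SiMe3)2, toluene, 0 → 70 °C
Reagents that add atoms: methyltriphenylphosphonium bromide, C[P+](c1ccccc1)(c1ccccc1)c1ccccc1.[Br-]
Why: Wittig methylenation with excess unstabilised ylide is the standard method for α-branched cyclohexanones next to a quaternary carbon, and any ylide-induced α-epimerisation can only reinforce the equatorial, thermodynamic side chain.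

Step 16
Reactants: 26 tert-butyldimethyl{[(1S,2S,3R)-2-methyl-4-methylidene-2-(4-methylpent-3-en-1-yl)-3-[2-(Oct)ethyl]cyclohexyl]oxy}silane
Product: 27 tert-butyldimethyl{[(1S,2S,3R)-2-methyl-4-methylidene-2-(4-methylpent-3-en-1-yl)-3-{2-[(1R,5R,6S)-1,5,6-trimethyl-5-(prop-2-yn-1-yl)-1,2,3,4,5,6,7,8-octahydronaphthalen-1-yl]ethyl}cyclohexyl]oxy}silane
Conditions: K2CO3, MeOH, rt
Reagents that add atoms: none
Why: Methanolysis of the alkynyl C–Si bond under mild base should release the terminal alkyne while the hindered secondary silyl ether stays.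

Step 17
Reactants: 28 (E)-(2-bromoethenyl)trimethylsilane; 29 hexacarbonylchromium
Product: 32 tetramethylammonium pentacarbonyl[(E)-3-(trimethylsilyl)prop-2-enoyl]chromate, via silylvinyllithium 30 (not isolated), via lithium acylchromate 31 (not isolated)
Conditions: t-BuLi (2 equiv), Et2O, −78 °C; then Cr(CO)6, Et2O, −78 °C → rt; then Me4NBr, H2O
Reagents that add atoms: tetramethylammonium bromide, C[N+](C)(C)C.[Br-]
Why: Fischer carbene-complex synthesis, in which bromine–lithium exchange keeps the E geometry, the vinyllithium adds to a carbonyl ligand of Cr(CO)6, and the acylchromate is isolated as its stable tetramethylammonium salt.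

Step 18
Reactants: 32 tetramethylammonium pentacarbonyl[(E)-3-(trimethylsilyl)prop-2-enoyl]chromate; 33 (4-methoxyphenyl)methanol
Product: 35 pentacarbonyl{[(4-methoxyphenyl)methoxy][(E)-2-(trimethylsilyl)ethenyl]carbene}chromium, via acetoxycarbene complex 34 (not isolated)
Conditions: AcBr, CH2Cl2, −40 °C; then 33, −40 → −10 °C
Reagents that add atoms: none
Why: O-Acylation of the acylchromate gives an electrophilic acyloxycarbene complex that should exchange with the alcohol by addition–elimination at the carbene carbon, the usual route to alkoxycarbene complexes with elaborate alkoxy groups; the β-silyl group blocks the conjugate addition and polymerisation that make the unsubstituted vinyl complex hard to handle.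

Step 19
Reactants: 27 tert-butyldimethyl{[(1S,2S,3R)-2-methyl-4-methylidene-2-(4-methylpent-3-en-1-yl)-3-{2-[(1R,5R,6S)-1,5,6-trimethyl-5-(prop-2-yn-1-yl)-1,2,3,4,5,6,7,8-octahydronaphthalen-1-yl]ethyl}cyclohexyl]oxy}silane; 35 pentacarbonyl{[(4-methoxyphenyl)methoxy][(E)-2-(trimethylsilyl)ethenyl]carbene}chromium
Product: 37 4-[(4-methoxyphenyl)methoxy]-2-(Terp)phenol, via aryl trimethylsilyl ether 36 (not isolated)
Conditions: 35 (1.5 equiv), THF, 50 °C, argon; then air, rt; then K2CO3, MeOH, 0 °C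
Reagents that add atoms: none
Why: Loss of one CO from 35 lets alkyne 27 coordinate and insert into the Cr=C bond with its unsubstituted carbon joined to the carbene carbon, CO insertion then gives a chromium-bound vinylketene, and 6π-electrocyclisation joins the ketene carbon to the silyl-bearing vinyl terminus to give a cyclohexa-2,4-dienone that should aromatise by 1,3-shift of SiMe3 from carbon to oxygen, the aryl trimethylsilyl ether 36 being methanolysed on work-up. The closest known reaction type is the Dötz benzannulation of alkoxy(alkenyl)carbene chromium complexes with terminal alkynes, in the known variant where a trans-2-silylvinyl complex stands in for the polymerisation-prone unsubstituted vinyl complex. Ring D, a six-membered carbocycle, is closed by thermal 6π-electrocyclic closure of the metal-bound dienylketene after the two insertions, so that three ring C–C bonds are formed (terminal alkyne carbon to carbene carbon, substituted alkyne carbon to CO carbon, CO carbon to vinyl terminus). No stereocentre is created, and the six existing ones are remote from the alkyne and cannot epimerise under these neutral conditions. The step needs regioselective alkyne insertion, which the steric difference between the CH2-substituted and the hydrogen-bearing alkyne carbon secures by placing the larger group next to the CO-derived carbon, so that the free hydroxyl ends up ortho to the benzylic CH2 and the carbene-derived ether oxygen para to that hydroxyl. It also needs selectivity for the alkyne over the three alkenes, which follows because alkoxycarbene complexes do not cyclopropanate unactivated, non-conjugated alkenes at 50 °C.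

Step 20
Reactants: 37 4-[(4-methoxyphenyl)methoxy]-2-(Terp)phenol
Product: 38 4-[(4-methoxyphenyl)methoxy]-2-(Terp)phenyl acetate
Conditions: Ac2O, pyridine, 4-(dimethylamino)pyridine (cat.), CH2Cl2, rt
Reagents that add atoms: acetic anhydride, CC(=O)OC(C)=O
Why: Acetylation masks the hydroxyl that must stay free in the target and makes the hydroquinone ring less electron-rich, so that it should not be oxidised to a quinone in step 21.

Step 21
Reactants: 38 4-[(4-methoxyphenyl)methoxy]-2-(Terp)phenyl acetate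
Product: 39 4-hydroxy-2-(Terp)phenyl acetate
Conditions: DDQ, CH2Cl2/aqueous phosphate buffer (pH 7), 0 °C → rt
Reagents that add atoms: none
Why: Oxidative cleavage of the 4-methoxybenzyl aryl ether by DDQ (hydride abstraction from the benzylic CH2, then hydrolysis of the oxocarbenium ion) under buffered conditions should leave the acetate, the silyl ether and the unactivated alkenes intact.

Step 22
Reactants: 39 4-hydroxy-2-(Terp)phenyl acetate
Product: 40 2-(Terp)-4-(sulfooxy)phenyl acetate
Conditions: SO3·pyridine, pyridine, 40 °C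
Reagents that add atoms: sulfur trioxide–pyridine complex, O=S(=O)([O-])[n+]1ccccc1
Why: O-Sulfation of the only free hydroxyl with the mild SO3·pyridine complex should not touch isolated alkenes, the acetate or the silyl ether.

Step 23
Reactants: 40 2-(Terp)-4-(sulfooxy)phenyl acetate
Product: 42 4-hydroxy-3-({(1R,2S,5R)-5-[2-((1R,2S,3S)-3-hydroxy-2-methyl-6-methylidene-2-(4-methylpent-3-en-1-yl)cyclohexyl)ethyl]-1,2,5-trimethyl-1,2,3,4,5,6,7,8-octahydronaphthalen-1-yl}methyl)phenyl hydrogen sulfate (CNP0426156.3), via phenol sulfate 41 (not isolated)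
Conditions: K2CO3, MeOH, rt; then Bu4NF, THF, 50 °C
Reagents that add atoms: none
Why: Methanolysis of the aryl acetate and fluoride cleavage of the hindered secondary silyl ether run under basic, non-acidic conditions in which the aryl sulfate monoanion and the exocyclic alkene should be stable.

Compound list
1 | 2-methylcyclohex-2-en-1-one | CC1=CCCCC1=O | starting material
2 | 3-bromo-1-(trimethylsilyl)prop-1-yne | C[Si](C)(C)C#CCBr | starting material
3 | bromomagnesium (3S)-2,3-dimethylcyclohex-1-en-1-olate | Br[Mg]OC1=C(C)[C@@H](C)CCC1 | intermediate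
4 | (2R,3S)-2,3-dimethyl-2-[3-(trimethylsilyl)prop-2-yn-1-yl]cyclohexan-1-one | O=C1CCC[C@H](C)[C@@]1(C)CC#C[Si](C)(C)C | intermediate
5 | potassium (5S,6R)-5,6-dimethyl-6-[3-(trimethylsilyl)prop-2-yn-1-yl]cyclohex-1-en-1-olate | [K]OC1=CCC[C@H](C)[C@@]1(C)CC#C[Si](C)(C)C | intermediate
6 | (5S,6R)-5,6-dimethyl-6-[3-(trimethylsilyl)prop-2-yn-1-yl]cyclohex-1-en-1-yl trifluoromethanesulfonate | FC(F)(F)S(=O)(=O)OC1=CCC[C@H](C)[C@@]1(C)CC#C[Si](C)(C)C | intermediate
7 | tributyl(ethenyl)stannane | C=C[Sn](CCCC)(CCCC)CCCC | starting material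
8 | (5S,6R)-1-ethenyl-5,6-dimethyl-6-[3-(trimethylsilyl)prop-2-yn-1-yl]cyclohex-1-ene | C=CC1=CCC[C@H](C)[C@@]1(C)CC#C[Si](C)(C)C | intermediate
9 | 2-methylprop-2-enal (methacrolein) | CC(=C)C=O | starting material
10 | (1S,5R,6S)-1,5,6-trimethyl-5-[3-(trimethylsilyl)prop-2-yn-1-yl]-1,2,3,5,6,7,8,8a-octahydronaphthalene-1-carbaldehyde (C8a epimers) | O=C[C@@]1(C)CCC=C2C1CC[C@H](C)[C@@]2(C)CC#C[Si](C)(C)C | intermediate
11 | (1S,5R,6S)-1,5,6-trimethyl-5-[3-(trimethylsilyl)prop-2-yn-1-yl]-1,2,3,4,5,6,7,8-octahydronaphthalene-1-carbaldehyde | O=C[C@@]1(C)CCCC2=C1CC[C@H](C)[C@@]2(C)CC#C[Si](C)(C)C | intermediate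
12 | (1R,5R,6S)-1-(2-methoxyethenyl)-1,5,6-trimethyl-5-[3-(trimethylsilyl)prop-2-yn-1-yl]-1,2,3,4,5,6,7,8-octahydronaphthalene (E/Z mixture) | COC=C[C@@]1(C)CCCC2=C1CC[C@H](C)[C@@]2(C)CC#C[Si](C)(C)C | intermediate
13 | 2-(Oct)acetaldehyde | O=CC[C@@]1(C)CCCC2=C1CC[C@H](C)[C@@]2(C)CC#C[Si](C)(C)C | intermediate
14 | (1S)-2-methylcyclohex-2-en-1-ol | CC1=CCCC[C@@H]1O | intermediate
15 | tert-butyldimethyl{[(1S)-2-methylcyclohex-2-en-1-yl]oxy}silane | CC1=CCCC[C@@H]1O[Si](C)(C)C(C)(C)C | intermediate
16 | (4S)-4-[(tert-butyldimethylsilyl)oxy]-3-methylcyclohex-2-en-1-one | O=C1CC[C@H](O[Si](C)(C)C(C)(C)C)C(C)=C1 | intermediate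
17 | 5-bromo-2-methylpent-2-ene | CC(C)=CCCBr | starting material
18 | (4-methylpent-3-en-1-yl)magnesium bromide | CC(C)=CCC[Mg]Br | intermediate
19 | tert-butyldimethyl{[(1S,2S)-2-methyl-2-(4-methylpent-3-en-1-yl)-4-[(trimethylsilyl)oxy]cyclohex-3-en-1-yl]oxy}silane | C[Si](C)(C)OC=1CC[C@H](O[Si](C)(C)C(C)(C)C)[C@@](C)(CCC=C(C)C)C=1 | intermediate
20 | lithium (3S,4S)-4-[(tert-butyldimethylsilyl)oxy]-3-methyl-3-(4-methylpent-3-en-1-yl)cyclohex-1-en-1-olate | [Li]OC=1CC[C@H](O[Si](C)(C)C(C)(C)C)[C@@](C)(CCC=C(C)C)C=1 | intermediate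
21 | (3S,4S)-4-[(tert-butyldimethylsilyl)oxy]-2-[1-hydroxy-2-(Oct)ethyl]-3-methyl-3-(4-methylpent-3-en-1-yl)cyclohexan-1-one (C2/carbinol epimer mixture) | O=C1CC[C@H](O[Si](C)(C)C(C)(C)C)[C@@](C)(CCC=C(C)C)C1C(O)C[C@@]1(C)CCCC2=C1CC[C@H](C)[C@@]2(C)CC#C[Si](C)(C)C | intermediate
22 | methanesulfonate of 21 | O=C1CC[C@H](O[Si](C)(C)C(C)(C)C)[C@@](C)(CCC=C(C)C)C1C(OS(C)(=O)=O)C[C@@]1(C)CCCC2=C1CC[C@H](C)[C@@]2(C)CC#C[Si](C)(C)C | intermediate
23 | (3S,4S)-4-[(tert-butyldimethylsilyl)oxy]-3-methyl-3-(4-methylpent-3-en-1-yl)-2-[2-(Oct)ethylidene]cyclohexan-1-one (E/Z mixture) | O=C1CC[C@H](O[Si](C)(C)C(C)(C)C)[C@@](C)(CCC=C(C)C)C1=CC[C@@]1(C)CCCC2=C1CC[C@H](C)[C@@]2(C)CC#C[Si](C)(C)C | intermediate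
24 | (3S,4S)-4-[(tert-butyldimethylsilyl)oxy]-3-methyl-3-(4-methylpent-3-en-1-yl)-2-[2-(Oct)ethyl]cyclohexan-1-one (C2 epimer mixture) | O=C1CC[C@H](O[Si](C)(C)C(C)(C)C)[C@@](C)(CCC=C(C)C)C1CC[C@@]1(C)CCCC2=C1CC[C@H](C)[C@@]2(C)CC#C[Si](C)(C)C | intermediate
25 | (2S,3S,4S)-4-[(tert-butyldimethylsilyl)oxy]-3-methyl-3-(4-methylpent-3-en-1-yl)-2-[2-(Oct)ethyl]cyclohexan-1-one | O=C1CC[C@H](O[Si](C)(C)C(C)(C)C)[C@@](C)(CCC=C(C)C)[C@@H]1CC[C@@]1(C)CCCC2=C1CC[C@H](C)[C@@]2(C)CC#C[Si](C)(C)C | intermediate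
26 | tert-butyldimethyl{[(1S,2S,3R)-2-methyl-4-methylidene-2-(4-methylpent-3-en-1-yl)-3-[2-(Oct)ethyl]cyclohexyl]oxy}silane | C=C1CC[C@H](O[Si](C)(C)C(C)(C)C)[C@@](C)(CCC=C(C)C)[C@@H]1CC[C@@]1(C)CCCC2=C1CC[C@H](C)[C@@]2(C)CC#C[Si](C)(C)C | intermediate
27 | tert-butyldimethyl{[(1S,2S,3R)-2-methyl-4-methylidene-2-(4-methylpent-3-en-1-yl)-3-{2-[(1R,5R,6S)-1,5,6-trimethyl-5-(prop-2-yn-1-yl)-1,2,3,4,5,6,7,8-octahydronaphthalen-1-yl]ethyl}cyclohexyl]oxy}silane | C=C1CC[C@H](O[Si](C)(C)C(C)(C)C)[C@@](C)(CCC=C(C)C)[C@@H]1CC[C@@]1(C)CCCC2=C1CC[C@H](C)[C@@]2(C)CC#C | intermediate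
28 | (E)-(2-bromoethenyl)trimethylsilane | C[Si](C)(C)/C=C/Br | starting material
29 | hexacarbonylchromium | O=C=[Cr](=C=O)(=C=O)(=C=O)(=C=O)=C=O | starting material
30 | (E)-[2-(trimethylsilyl)ethenyl]lithium | [Li]/C=C/[Si](C)(C)C | intermediate
31 | lithium pentacarbonyl[(E)-3-(trimethylsilyl)prop-2-enoyl]chromate | [Li+].[O-]C(/C=C/[Si](C)(C)C)=[Cr](=C=O)(=C=O)(=C=O)(=C=O)=C=O | intermediate
32 | tetramethylammonium pentacarbonyl[(E)-3-(trimethylsilyl)prop-2-enoyl]chromate | C[N+](C)(C)C.[O-]C(/C=C/[Si](C)(C)C)=[Cr](=C=O)(=C=O)(=C=O)(=C=O)=C=O | intermediate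
33 | (4-methoxyphenyl)methanol | COc1ccc(CO)cc1 | starting material
34 | pentacarbonyl{acetoxy[(E)-2-(trimethylsilyl)ethenyl]carbene}chromium | CC(=O)OC(/C=C/[Si](C)(C)C)=[Cr](=C=O)(=C=O)(=C=O)(=C=O)=C=O | intermediate
35 | pentacarbonyl{[(4-methoxyphenyl)methoxy][(E)-2-(trimethylsilyl)ethenyl]carbene}chromium | COc1ccc(COC(/C=C/[Si](C)(C)C)=[Cr](=C=O)(=C=O)(=C=O)(=C=O)=C=O)cc1 | intermediate
36 | trimethyl{4-[(4-methoxyphenyl)methoxy]-2-(Terp)phenoxy}silane | C=C1CC[C@H](O[Si](C)(C)C(C)(C)C)[C@@](C)(CCC=C(C)C)[C@@H]1CC[C@@]1(C)CCCC2=C1CC[C@H](C)[C@@]2(C)Cc1cc(OCc2ccc(OC)cc2)ccc1O[Si](C)(C)C | intermediate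
37 | 4-[(4-methoxyphenyl)methoxy]-2-(Terp)phenol | C=C1CC[C@H](O[Si](C)(C)C(C)(C)C)[C@@](C)(CCC=C(C)C)[C@@H]1CC[C@@]1(C)CCCC2=C1CC[C@H](C)[C@@]2(C)Cc1cc(OCc2ccc(OC)cc2)ccc1O | intermediate
38 | 4-[(4-methoxyphenyl)methoxy]-2-(Terp)phenyl acetate | C=C1CC[C@H](O[Si](C)(C)C(C)(C)C)[C@@](C)(CCC=C(C)C)[C@@H]1CC[C@@]1(C)CCCC2=C1CC[C@H](C)[C@@]2(C)Cc1cc(OCc2ccc(OC)cc2)ccc1OC(C)=O | intermediate
39 | 4-hydroxy-2-(Terp)phenyl acetate | C=C1CC[C@H](O[Si](C)(C)C(C)(C)C)[C@@](C)(CCC=C(C)C)[C@@H]1CC[C@@]1(C)CCCC2=C1CC[C@H](C)[C@@]2(C)Cc1cc(O)ccc1OC(C)=O | intermediate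
40 | 2-(Terp)-4-(sulfooxy)phenyl acetate | C=C1CC[C@H](O[Si](C)(C)C(C)(C)C)[C@@](C)(CCC=C(C)C)[C@@H]1CC[C@@]1(C)CCCC2=C1CC[C@H](C)[C@@]2(C)Cc1cc(OS(=O)(=O)O)ccc1OC(C)=O | intermediate
41 | 4-hydroxy-3-(Terp)phenyl hydrogen sulfate | C=C1CC[C@H](O[Si](C)(C)C(C)(C)C)[C@@](C)(CCC=C(C)C)[C@@H]1CC[C@@]1(C)CCCC2=C1CC[C@H](C)[C@@]2(C)Cc1cc(OS(=O)(=O)O)ccc1O | intermediate
42 | 4-hydroxy-3-({(1R,2S,5R)-5-[2-((1R,2S,3S)-3-hydroxy-2-methyl-6-methylidene-2-(4-methylpent-3-en-1-yl)cyclohexyl)ethyl]-1,2,5-trimethyl-1,2,3,4,5,6,7,8-octahydronaphthalen-1-yl}methyl)phenyl hydrogen sulfate (CNP0426156.3) | C=C1CC[C@H](O)[C@@](C)(CCC=C(C)C)[C@@H]1CC[C@@]1(C)CCCC2=C1CC[C@H](C)[C@@]2(C)Cc1cc(OS(=O)(=O)O)ccc1O | target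

Total step count: 23. Longest linear sequence: 17 steps (steps 1–7, 12–16 and 19–23).

Steps most likely to fail

Step 19 (benzannulation). The 4-methoxybenzyl–oxygen bond of the electron-poor carbene ligand may ionise, or 35 may decompose thermally, before the neopentyl-type alkyne has inserted; CO insertion may also be bypassed. The fallback sets out from acylchromate 32 and alkyne 27 and comes back at 41. Compound 32 is O-methylated with Me3OBF4 to the robust pentacarbonyl{methoxy[(E)-2-(trimethylsilyl)ethenyl]carbene}chromium F1. Its benzannulation with 27 (THF, 50 °C) is worked up oxidatively with (NH4)2Ce(NO3)6 in aqueous MeCN at 0 °C, which removes chromium and turns the crude 4-methoxyaryl silyl ether into 2-(Terp)cyclohexa-2,5-diene-1,4-dione F2. Na2S2O4 reduces this to 2-(Terp)benzene-1,4-diol F3. One equivalent of SO3·pyridine should then sulfate the unhindered hydroxyl (flanked by two ring hydrogens) in preference to the one shielded by the neopentyl-type CH2, giving 41, which continues with the fluoride treatment of step 23. The two oxygens are then told apart by sterics and not by the carbene substituent.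

Step 4 (Diels–Alder reaction). The hindered, chiral diene may discriminate poorly between the faces of the catalyst-bound enal, eroding the configuration of the new quaternary carbon; the cycloaddition may also be slow or lose regiocontrol. The fallback sets out from diene 8 and comes back at aldehyde 11. The more reactive 2,2,2-trifluoroethyl acrylate is used with the oxazaborolidinium enantiomer that gives the endo adduct 2,2,2-trifluoroethyl (1S,5R,6S,8aS)-5,6-dimethyl-5-[3-(trimethylsilyl)prop-2-yn-1-yl]-1,2,3,5,6,7,8,8a-octahydronaphthalene-1-carboxylate F4. LiN(i-Pr)2 and MeI should methylate its ester enolate on the face of H-8a, anti to the C8 methylene, so that the quaternary centre is set by relay from C8a in 2,2,2-trifluoroethyl (1S,5R,6S,8aR)-1,5,6-trimethyl-5-[3-(trimethylsilyl)prop-2-yn-1-yl]-1,2,3,5,6,7,8,8a-octahydronaphthalene-1-carboxylate F5. TsOH·H2O moves the alkene as in step 5 to give 2,2,2-trifluoroethyl (1S,5R,6S)-1,5,6-trimethyl-5-[3-(trimethylsilyl)prop-2-yn-1-yl]-1,2,3,4,5,6,7,8-octahydronaphthalene-1-carboxylate F6, and i-Bu2AlH (CH2Cl2, −78 °C) reduces the ester to aldehyde 11.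

Step 5 (alkene migration). Equilibration may stop short, or the long-lived tertiary cation may undergo Wagner–Meerwein shifts or be captured by the alkyne under prolonged acid. The fallback sets out from adduct 10 and comes back at 11. Anhydrous HCl (CH2Cl2, −78 °C) adds in the Markovnikov sense to give (1S,5R,6S)-4a-chloro-1,5,6-trimethyl-5-[3-(trimethylsilyl)prop-2-yn-1-yl]decahydronaphthalene-1-carbaldehyde F7, the cation being trapped at once by chloride. LiBr and Li2CO3 in DMF (120 °C) should then eliminate HCl toward the more substituted (Zaitsev) C4a=C8a alkene to give 11.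

Further compounds
F1 | step 19 | pentacarbonyl{methoxy[(E)-2-(trimethylsilyl)ethenyl]carbene}chromium | COC(/C=C/[Si](C)(C)C)=[Cr](=C=O)(=C=O)(=C=O)(=C=O)=C=O
F2 | step 19 | 2-(Terp)cyclohexa-2,5-diene-1,4-dione | C=C1CC[C@H](O[Si](C)(C)C(C)(C)C)[C@@](C)(CCC=C(C)C)[C@@H]1CC[C@@]1(C)CCCC2=C1CC[C@H](C)[C@@]2(C)CC1=CC(=O)C=CC1=O
F3 | step 19 | 2-(Terp)benzene-1,4-diol | C=C1CC[C@H](O[Si](C)(C)C(C)(C)C)[C@@](C)(CCC=C(C)C)[C@@H]1CC[C@@]1(C)CCCC2=C1CC[C@H](C)[C@@]2(C)Cc1cc(O)ccc1O
F4 | step 4 | 2,2,2-trifluoroethyl (1S,5R,6S,8aS)-5,6-dimethyl-5-[3-(trimethylsilyl)prop-2-yn-1-yl]-1,2,3,5,6,7,8,8a-octahydronaphthalene-1-carboxylate | FC(F)(F)COC(=O)[C@H]1CCC=C2[C@H]1CC[C@H](C)[C@@]2(C)CC#C[Si](C)(C)C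
F5 | step 4 | 2,2,2-trifluoroethyl (1S,5R,6S,8aR)-1,5,6-trimethyl-5-[3-(trimethylsilyl)prop-2-yn-1-yl]-1,2,3,5,6,7,8,8a-octahydronaphthalene-1-carboxylate | FC(F)(F)COC(=O)[C@@]1(C)CCC=C2[C@H]1CC[C@H](C)[C@@]2(C)CC#C[Si](C)(C)C
F6 | step 4 | 2,2,2-trifluoroethyl (1S,5R,6S)-1,5,6-trimethyl-5-[3-(trimethylsilyl)prop-2-yn-1-yl]-1,2,3,4,5,6,7,8-octahydronaphthalene-1-carboxylate | FC(F)(F)COC(=O)[C@@]1(C)CCCC2=C1CC[C@H](C)[C@@]2(C)CC#C[Si](C)(C)C
F7 | step 5 | (1S,5R,6S)-4a-chloro-1,5,6-trimethyl-5-[3-(trimethylsilyl)prop-2-yn-1-yl]decahydronaphthalene-1-carbaldehyde (C4a/C8a epimers) | O=C[C@@]1(C)CCCC2(Cl)C1CC[C@H](C)[C@@]2(C)CC#C[Si](C)(C)C
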